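The examiner puts a flask of Ja, Jc, Jd and Je to a candidate who has Friday's run in hand.

in all of them: Ja 0.0010 M
- Friday's: Jc 1 mM; Jd 0.50 mM; Je 0.50 mM; run made earlier
- flask: Jc 1.00 mM; Jd 1.00 mM; Je 0.500 mM; time 6.0 min

Friday's run (percent of the Ja charged)

| time / s | Jf / % | Jg / % |
|---|---|---|
| 10.0 | 27.0 | 42.5 |
| 15.0 | 35.8 | 48.2 |
| 40.0 | 45.5 | 48.5 |

(readings scatter by 1 percentage point)

- ratio of Jf to Jg at 0.40 s
- ratio of Jf to Jg at 6.0 min

Examiner: What does Jg tell you in Friday's run?

Candidate: It reads 48.5% of the Ja charged at 40.0 s, about the 0.50 mM of Jd charged, so in Friday's run each Jg seems to take one Jd, and Jd looks like the limiting reagent for Jg. On that count the reading at 15.0 s leaves about 0.0180 mM of Jd.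

Examiner: And the early end of the new flask?

Candidate: Friday's reading of [Jf]/[Jg] at 10.0 s is 0.635. If Jd competes for a precursor shared by both products, the ratio of their rates of formation goes as one over [Jd] at a given [Jc]. The new flask has 2.00 times Friday's Jd charge and the same Jc charge, so my rough answer for it, scaled on the charges, is 0.318.

Examiner: Is the Jf safe at the late end?

Candidate: Friday's readings stop at 40.0 s, so I carry one number, the Jd surplus: the Jd left once Ja has been shared out at that ratio. For the new flask it is 0.241 mM, whereas the count for Friday's run at 15.0 s gave less. My late ratio in the new flask is therefore about 0.318 if Jf stays, and lower if Jd attacks Jf.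

The forecast gives 0.2 and then 0.29, a ratio that rises, holding that Ja is “partitioned between Jd, giving Jg, and Je, giving Jf”. My early value is higher, and I expect the ratio to stay level or fall.

The flask gives 0.239 at 0.40 s and 0.122 at 6.0 min.

    Jc + Je → Jh (k = 310 L mol⁻¹ s⁻¹)
    Jc + Jb → Jf (k = 910 L mol⁻¹ s⁻¹)
    Jd + Jf → Jj (k = 15.0 L mol⁻¹ s⁻¹)
    Jd + Jb → Jg (k = 3700 L mol⁻¹ s⁻¹)
    Ja → Jb (k = 0.160 s⁻¹)

In this flask Jd stands at 0.186 mM after 0.600 min, against the reckoned surplus of 0.241 mM, and the half-life of Jf by the step from Jd + Jf to Jj alone, the other concentrations as charged, is 0.77 min, shorter than the 6.0 min of the run, with Jf at 9.70% of the Ja charged beside Jj at 10.9% at 6.00 min. In the neighbour charged with 0.0040 M of Jd, the same reckoning gives a surplus of 3.07 mM, and at 6.00 min that flask holds 75.0% of its Jd charge and 0% of Jf.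

(The readings are simulated with made-up constants, noise included.)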